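The oxirane's C5–O bond is traced back to the C4 hydroxyl. In the six-membered ring (C1 ketone, C2 nitrogen, C3, C4 carbinol, C5–C6 oxirane) the C4–OH and the C5 oxygen sit cis on neighbouring carbons, so a two-atom O–B link can hand oxygen from C4–O to C5. One catalytic oxa-Michael addition of a phenylboronic hemiester to an achiral, mirror-symmetric 4-hydroxycyclohexadienone, whose C4 carries the future side-chain carbon as a dioxolane, tells the two enone arms apart, closes a cis-fused dioxaborolane and sets C4 and C5 together. Bromination at C6 and ring closure then give the oxirane; nitrogen and both polyene chains are attached afterwards.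

Key step: step 3

Remark: ring atoms are numbered C1 (ketone), C2 (N-bearing), C3, C4 (carbinol), C5 and C6 (oxirane), and C7 is the carbon on C4; which pseudo-enantiomer of the cinchona catalyst leads to the (4S,5R) boronate cannot be assigned in advance, so the quinine-derived one is written and the quinidine-derived one takes its place if the sense is reversed.

Step 1
Reactants: 1 4-hydroxybenzaldehyde; 2 ethylene glycol
Product: 3 4-(1,3-dioxolan-2-yl)phenol
Conditions: HC(OEt)3, p-TsOH·H2O (cat.), THF, rt; Et3N quench
Reagents that add atoms: none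
Why: Acid-catalysed acetalisation driven by the orthoformate as water scavenger should give the cyclic acetal, which tolerates the free phenol better than an open-chain acetal because its ring opening is reversible.

Step 2
Reactants: 3 4-(1,3-dioxolan-2-yl)phenol
Product: 5 4-(1,3-dioxolan-2-yl)-4-hydroxycyclohexa-2,5-dien-1-one, via hydroperoxide 4 (not isolated)
Conditions: KHSO5 (Oxone, 2KHSO5·KHSO4·K2SO4), NaHCO3, MeCN/H2O, rt; then Na2S2O3
Reagents that add atoms: potassium peroxymonosulfate, [K+].[O-]S(=O)(=O)OO
Why: Oxidative dearomatisation of a para-substituted phenol by singlet oxygen released from buffered peroxymonosulfate should give the para-hydroperoxide 4, which thiosulfate reduces to the quinol while the mildly basic medium spares the acetal; no stereocentre arises because 5 has a mirror plane through C1, C4 and C7.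

Step 3
Reactants: 5 4-(1,3-dioxolan-2-yl)-4-hydroxycyclohexa-2,5-dien-1-one; 6 phenylboronic acid
Product: 8 (4S,5R)-4-(1,3-dioxolan-2-yl)-4,5-dihydroxycyclohex-2-en-1-one 4,5-O-phenylboronate (cis-fused dioxaborolane), via boronic hemiester 7 (not isolated)
Conditions: 6 (1.2 equiv), 9-amino-9-deoxy-epi-quinine N-[3,5-bis(trifluoromethyl)phenyl]thiourea (10–20 mol %), 4 Å molecular sieves, toluene, rt
Reagents that add atoms: none
Why: Proposed new method: phenylboronic acid condenses reversibly with the tertiary C4 hydroxyl to hemiester 7, the quinuclidine nitrogen of the catalyst complexes boron and makes the remaining B–OH nucleophilic while the thiourea hydrogen-bonds the C1 carbonyl, and this oxygen adds intramolecularly to C5, the enol then being protonated at C6. The closest known reaction types are the amine–thiourea-catalysed oxa-Michael addition of boronic hemiesters to γ-hydroxy enones and desymmetrising oxa-Michael additions to 4-hydroxycyclohexadienones; joining them on a quinol with a tertiary carbinol is the new element. The 1,3,2-dioxaborolane ring closes in a 5-exo-trig mode. C5 is fixed relative to C4 by the two-atom O–B tether, which can only reach the ring face that carries the C4 oxygen (cis fusion), and C4 becomes a stereocentre because the catalyst chooses between the enantiotopic carbons C5 and C3. The step needs enantiotopic-group selectivity and a single addition: the first is the task of the catalyst, the second follows because the cyclic boronate has neither a further B–OH nor a free hydroxyl, and the mirror plane of 5 leaves no regio- or diastereomeric alternative.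

Step 4
Reactants: 8 (4S,5R)-4-(1,3-dioxolan-2-yl)-4,5-dihydroxycyclohex-2-en-1-one 4,5-O-phenylboronate
Product: 10 (4S,5S,6R)-6-bromo-4-(1,3-dioxolan-2-yl)-4,5-dihydroxycyclohex-2-en-1-one 4,5-O-phenylboronate (bromine trans to the C5 oxygen), via silyl dienol ether 9 (not isolated)
Conditions: TMSOTf, Et3N, CH2Cl2, −78 → 0 °C; then NBS, THF, −78 °C
Reagents that add atoms: N-bromosuccinimide, O=C1CCC(=O)N1Br; trimethylsilyl triflate, C[Si](C)(C)OS(=O)(=O)C(F)(F)F (its silyl group stays only in 9)
Why: Soft enolisation (silyl triflate/amine) can only go toward C6 because C4 is quaternary and gives the cross-conjugated silyl dienol ether 9 without a free enolate that could expel the C5 oxygen, and electrophilic α'-bromination of this enol ether by NBS should occur mainly on the face opposite the neighbouring C5–O bond, which sets C6.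

Step 5
Reactants: 10 (4S,5S,6R)-6-bromo-4-(1,3-dioxolan-2-yl)-4,5-dihydroxycyclohex-2-en-1-one 4,5-O-phenylboronate
Product: 12 (4S,5R,6S)-4-(1,3-dioxolan-2-yl)-5,6-epoxy-4-hydroxycyclohex-2-en-1-one (oxirane cis to the C4 hydroxyl), via bromodiol 11 (not isolated)
Conditions: K2CO3, MeOH, 0 °C; aq. NH4Cl
Reagents that add atoms: none
Why: Methanolysis of the boronate frees the C5 alkoxide, which displaces the anti bromide at C6 in an intramolecular SN2 reaction (halohydrin-to-epoxide closure) with inversion, so the oxirane oxygen is the tethered C5 oxygen and lies cis to the C4 hydroxyl; a syn-bromide epimer cannot close and should be drained into the anti epimer by reversible enolisation or bromide exchange at C6.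

Step 6
Reactants: 12 (4S,5R,6S)-4-(1,3-dioxolan-2-yl)-5,6-epoxy-4-hydroxycyclohex-2-en-1-one
Product: 13 (4S,5R,6S)-4-(1,3-dioxolan-2-yl)-5,6-epoxy-4-hydroxy-2-iodocyclohex-2-en-1-one
Conditions: I2, pyridine, CH2Cl2, 0 °C → rt
Reagents that add atoms: iodine, II
Why: α-Iodination of the enone by the iodine/pyridine conjugate-addition, iodination and elimination sequence (Baylis–Hillman-type mechanism) is established for epoxy cyclohexenones and can only functionalise C2, the sole enone α-carbon, without touching a stereocentre.

Step 7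
Reactants: 14 ethyl (2E,4E)-hexa-2,4-dienoate (ethyl sorbate)
Product: 15 ethyl (2E,4E)-6-bromohexa-2,4-dienoate
Conditions: NBS, (PhCO2)2 (cat.), PhCl, 100 °C
Reagents that add atoms: N-bromosuccinimide, O=C1CCC(=O)N1Br
Why: Wohl–Ziegler radical bromination attacks the terminal allylic methyl group because the delocalised radical is trapped at the end that keeps the dienoate conjugation.

Step 8
Reactants: 15 ethyl (2E,4E)-6-bromohexa-2,4-dienoate
Product: 16 ethyl (2E,4E)-6-(diethoxyphosphoryl)hexa-2,4-dienoate
Conditions: P(OEt)3 (neat), 120 °C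
Reagents that add atoms: triethyl phosphite, CCOP(OCC)OCC
Why: Michaelis–Arbuzov reaction of the primary allylic bromide with the phosphite gives the phosphonate with loss of bromoethane.

Step 9
Reactants: 17 (R)-2-methylbutanoic acid
Product: 18 (R)-2-methylbutan-1-ol
Conditions: LiAlH4, Et2O, 0 °C → rt; H2O, aq. NaOH work-up
Reagents that add atoms: none
Why: Hydride reduction of the carboxylic acid passes through the carboxylate, which is not enolised, so the (R) centre is carried through unchanged.

Step 10
Reactants: 18 (R)-2-methylbutan-1-ol; 16 ethyl (2E,4E)-6-(diethoxyphosphoryl)hexa-2,4-dienoate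
Product: 20 ethyl (2E,4E,6E,8R)-8-methyldeca-2,4,6-trienoate, via (R)-2-methylbutanal 19 (not isolated)
Conditions: (COCl)2, DMSO, iPr2NEt, CH2Cl2, −78 °C; cold aqueous wash; dried solution of 19 added to 16, LiN(SiMe3)2, THF, −78 → 0 °C
Reagents that add atoms: none
Why: Swern oxidation at low temperature should give the α-branched aldehyde 19 without epimerisation, and the vinylogous Horner–Wadsworth–Emmons olefination through the α-carbon of the lithiated phosphonate should form the new C6=C7 bond with E geometry (reversible addition, then elimination) while the E,E-diene of the reagent is kept.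

Step 11
Reactants: 20 ethyl (2E,4E,6E,8R)-8-methyldeca-2,4,6-trienoate
Product: 21 (2E,4E,6E,8R)-8-methyldeca-2,4,6-trienamide
Conditions: AlMe3, NH4Cl, toluene, 50 °C; dil. HCl work-up
Reagents that add atoms: ammonium chloride, [NH4+].[Cl-]
Why: Aluminium amide aminolysis of the ester (Weinreb-type, reagent formed from AlMe3 and NH4Cl) should convert it into the primary amide by acyl substitution without addition to the triene.

Step 12
Reactants: 13 (4S,5R,6S)-4-(1,3-dioxolan-2-yl)-5,6-epoxy-4-hydroxy-2-iodocyclohex-2-en-1-one; 21 (2E,4E,6E,8R)-8-methyldeca-2,4,6-trienamide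
Product: 22 N-[(4S,5R,6S)-4-(1,3-dioxolan-2-yl)-5,6-epoxy-4-hydroxy-1-oxocyclohex-2-en-2-yl] (2E,4E,6E,8R)-8-methyldeca-2,4,6-trienamide
Conditions: CuI (20 mol %), N,N'-dimethylethylenediamine, Cs2CO3, THF, 50 °C, dark
Reagents that add atoms: none
Why: Goldberg-type copper-catalysed C–N coupling of a vinyl iodide with a primary amide proceeds with retention at the sp2 carbon; the tertiary alcohol cannot compete because it would close a four-membered ring, and the carbonate base is mild enough for the epoxy ketone.

Step 13
Reactants: 16 ethyl (2E,4E)-6-(diethoxyphosphoryl)hexa-2,4-dienoate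
Product: 23 (2E,4E)-6-(diethoxyphosphoryl)hexa-2,4-dienoic acid
Conditions: LiOH·H2O, THF/H2O, rt; then aq. HCl to pH 2
Reagents that add atoms: lithium hydroxide, [Li+].[OH-]
Why: Saponification of the conjugated ethyl ester by hydroxide at room temperature leaves the phosphonate diester untouched.

Step 14
Reactants: 24 cyclopentane-1,3-dione
Product: 25 2-nitrocyclopentane-1,3-dione (enol form)
Conditions: fuming HNO3, CH2Cl2, 0 °C
Reagents that add atoms: nitric acid, O[N+](=O)[O-]
Why: Electrophilic nitration of the enolised 1,3-dione occurs at C2, its only nucleophilic carbon.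

Step 15
Reactants: 25 2-nitrocyclopentane-1,3-dione
Product: 26 2-amino-3-hydroxycyclopent-2-en-1-one hydrochloride
Conditions: H2 (1 atm), Pd/C, HCl, MeOH, rt
Reagents that add atoms: hydrogen chloride, Cl
Why: Catalytic hydrogenation reduces the nitro group to the amine, which is trapped as its hydrochloride because the free enaminone is sensitive to air.

Step 16
Reactants: 23 (2E,4E)-6-(diethoxyphosphoryl)hexa-2,4-dienoic acid; 26 2-amino-3-hydroxycyclopent-2-en-1-one hydrochloride
Product: 27 diethyl [(2E,4E)-6-[(2-hydroxy-5-oxocyclopent-1-en-1-yl)amino]-6-oxohexa-2,4-dien-1-yl]phosphonate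
Conditions: EDC·HCl, HOBt, Et3N, DMF, 0 °C → rt
Reagents that add atoms: none
Why: Carbodiimide/hydroxybenzotriazole amide coupling acylates the amino group, and any O-acyl isomer formed on the enol should rearrange to the more stable N-acyl compound (O-to-N acyl shift).

Step 17
Reactants: 22 N-[(4S,5R,6S)-4-(1,3-dioxolan-2-yl)-5,6-epoxy-4-hydroxy-1-oxocyclohex-2-en-2-yl] (2E,4E,6E,8R)-8-methyldeca-2,4,6-trienamide
Product: 28 N-[(4S,5R,6S)-5,6-epoxy-4-formyl-4-hydroxy-1-oxocyclohex-2-en-2-yl] (2E,4E,6E,8R)-8-methyldeca-2,4,6-trienamide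
Conditions: CF3CO2H/H2O (9:1), 0 °C, dark; used crude
Reagents that add atoms: water, O
Why: Acid-catalysed acetal hydrolysis frees the C7 aldehyde; the inductive deactivation that makes this acetal slow also protects the oxirane and the tertiary carbinol from ionisation, and the 2-acylamino enone resists hydrolysis because C-protonation would place a cation next to the ketone.

Step 18
Reactants: 28 N-[(4S,5R,6S)-5,6-epoxy-4-formyl-4-hydroxy-1-oxocyclohex-2-en-2-yl] (2E,4E,6E,8R)-8-methyldeca-2,4,6-trienamide; 27 diethyl [(2E,4E)-6-[(2-hydroxy-5-oxocyclopent-1-en-1-yl)amino]-6-oxohexa-2,4-dien-1-yl]phosphonate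
Product: 29 CNP0596887.4, (2E,4E,6E,8R)-N-[(1S,5S,6R)-5-hydroxy-5-[(1E,3E,5E)-7-[(2-hydroxy-5-oxocyclopent-1-en-1-yl)amino]-7-oxohepta-1,3,5-trien-1-yl]-2-oxo-7-oxabicyclo[4.1.0]hept-3-en-3-yl]-8-methyldeca-2,4,6-trienamide
Conditions: 27 (2.5 equiv), LiN(SiMe3)2 (5 equiv), THF, −78 °C; then 28, −78 → 0 °C; pH 5 buffer
Reagents that add atoms: none
Why: Vinylogous Horner–Wadsworth–Emmons olefination with the dianion of 27 (enolate plus phosphonate carbanion, as in dianion olefinations of phosphono acids) should attack only the aldehyde, the ketone being far less electrophilic, and form the new alkene at C7 with E geometry while the existing E,E-diene of the reagent is kept.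

Compound list
1 | 4-hydroxybenzaldehyde | O=Cc1ccc(O)cc1 | starting material
2 | ethylene glycol | OCCO | starting material
3 | 4-(1,3-dioxolan-2-yl)phenol | Oc1ccc(cc1)C1OCCO1 | intermediate
4 | 4-(1,3-dioxolan-2-yl)-4-hydroperoxycyclohexa-2,5-dien-1-one (not isolated) | O=C1C=CC(OO)(C2OCCO2)C=C1 | intermediate
5 | 4-(1,3-dioxolan-2-yl)-4-hydroxycyclohexa-2,5-dien-1-one | O=C1C=CC(O)(C2OCCO2)C=C1 | intermediate
6 | phenylboronic acid | OB(O)c1ccccc1 | starting material
7 | hemiester of phenylboronic acid with the C4 hydroxyl of 5 (not isolated) | O=C1C=CC(OB(O)c2ccccc2)(C3OCCO3)C=C1 | intermediate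
8 | (4S,5R)-4-(1,3-dioxolan-2-yl)-4,5-dihydroxycyclohex-2-en-1-one 4,5-O-phenylboronate, cis-fused | C1=C[C@]2(C3OCCO3)OB(c4ccccc4)O[C@@H]2CC1=O | intermediate
9 | (4S,5R) trimethylsilyl dienol ether of 8 (C1–OSiMe3, C1=C6 and C2=C3; not isolated) | C1=C[C@]2(C3OCCO3)OB(c4ccccc4)O[C@@H]2C=C1O[Si](C)(C)C | intermediate
10 | (4S,5S,6R)-6-bromo-4-(1,3-dioxolan-2-yl)-4,5-dihydroxycyclohex-2-en-1-one 4,5-O-phenylboronate, bromine trans to the C5 oxygen | C1=C[C@]2(C3OCCO3)OB(c4ccccc4)O[C@@H]2[C@@H](Br)C1=O | intermediate
11 | (4S,5S,6R)-6-bromo-4-(1,3-dioxolan-2-yl)-4,5-dihydroxycyclohex-2-en-1-one (not isolated) | C1=C[C@@](O)(C2OCCO2)[C@H](O)[C@@H](Br)C1=O | intermediate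
12 | (4S,5R,6S)-4-(1,3-dioxolan-2-yl)-5,6-epoxy-4-hydroxycyclohex-2-en-1-one | C1=C[C@@](O)(C3OCCO3)[C@@H]2O[C@@H]2C1=O | intermediate
13 | (4S,5R,6S)-4-(1,3-dioxolan-2-yl)-5,6-epoxy-4-hydroxy-2-iodocyclohex-2-en-1-one | IC1=C[C@@](O)(C3OCCO3)[C@@H]2O[C@@H]2C1=O | intermediate
14 | ethyl (2E,4E)-hexa-2,4-dienoate | CCOC(=O)/C=C/C=C/C | starting material
15 | ethyl (2E,4E)-6-bromohexa-2,4-dienoate | CCOC(=O)/C=C/C=C/CBr | intermediate
16 | ethyl (2E,4E)-6-(diethoxyphosphoryl)hexa-2,4-dienoate | CCOC(=O)/C=C/C=C/CP(=O)(OCC)OCC | intermediate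
17 | (R)-2-methylbutanoic acid | CC[C@@H](C)C(O)=O | starting material
18 | (R)-2-methylbutan-1-ol | CC[C@@H](C)CO | intermediate
19 | (R)-2-methylbutanal (not isolated) | CC[C@@H](C)C=O | intermediate
20 | ethyl (2E,4E,6E,8R)-8-methyldeca-2,4,6-trienoate | CC[C@@H](C)/C=C/C=C/C=C/C(=O)OCC | intermediate
21 | (2E,4E,6E,8R)-8-methyldeca-2,4,6-trienamide | CC[C@@H](C)/C=C/C=C/C=C/C(N)=O | intermediate
22 | N-[(4S,5R,6S)-4-(1,3-dioxolan-2-yl)-5,6-epoxy-4-hydroxy-1-oxocyclohex-2-en-2-yl] (2E,4E,6E,8R)-8-methyldeca-2,4,6-trienamide | CC[C@@H](C)/C=C/C=C/C=C/C(=O)NC1=C[C@@](O)(C3OCCO3)[C@@H]2O[C@@H]2C1=O | intermediate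
23 | (2E,4E)-6-(diethoxyphosphoryl)hexa-2,4-dienoic acid | OC(=O)/C=C/C=C/CP(=O)(OCC)OCC | intermediate
24 | cyclopentane-1,3-dione | O=C1CCC(=O)C1 | starting material
25 | 2-nitrocyclopentane-1,3-dione, drawn as its enol 3-hydroxy-2-nitrocyclopent-2-en-1-one | O=C1CCC(O)=C1[N+](=O)[O-] | intermediate
26 | 2-amino-3-hydroxycyclopent-2-en-1-one hydrochloride | NC1=C(O)CCC1=O.Cl | intermediate
27 | diethyl [(2E,4E)-6-[(2-hydroxy-5-oxocyclopent-1-en-1-yl)amino]-6-oxohexa-2,4-dien-1-yl]phosphonate | CCOP(=O)(OCC)C/C=C/C=C/C(=O)NC1=C(O)CCC1=O | intermediate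
28 | N-[(4S,5R,6S)-5,6-epoxy-4-formyl-4-hydroxy-1-oxocyclohex-2-en-2-yl] (2E,4E,6E,8R)-8-methyldeca-2,4,6-trienamide | CC[C@@H](C)/C=C/C=C/C=C/C(=O)NC1=C[C@@](O)(C=O)[C@@H]2O[C@@H]2C1=O | intermediate
29 | CNP0596887.4; ring core (4S,5R,6S), side chain (8R), all alkenes E | CC[C@@H](C)/C=C/C=C/C=C/C(=O)NC1=C[C@@](O)(/C=C/C=C/C=C/C(=O)NC2=C(O)CCC2=O)[C@@H]2O[C@@H]2C1=O | target

Total step count: 18 (nine in the main line, five for amide 21 including the shared phosphonate 16, four for reagent 27).
Longest linear sequence: 9 steps (steps 1–6, 12, 17 and 18).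

Steps most likely to fail

Step 3 (labelled). Three processes threaten it: the hindered tertiary hydroxyl may form the hemiester only slowly, a catalyst developed for open-chain enones may discriminate poorly between the two enone arms, and the adduct may revert by β-elimination. The fallback uses known chemistry and sets out from 5. Hydroxyl-directed nucleophilic epoxidation (Ti(OiPr)4, t-BuOOH, CH2Cl2, −20 °C) delivers the metal-bound peroxide from the C4 oxygen, the peroxide counterpart of the boron tether, and so places the oxirane syn to the hydroxyl. It should give the racemic syn-epoxy quinol, that is 12 together with its mirror image, the (4R,5S,6R)-epoxide F1. Preparative chromatography on a chiral stationary phase separates the two, and the route is rejoined at 12, so that steps 3 to 5 are bypassed.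

Step 17. The acetal is deactivated by three neighbouring oxygens and may need acid strong enough to isomerise or hydrate the trienamide chain, and the freed α-hydroxy aldehyde may undergo α-ketol rearrangement while it waits. The fallback unmasks the aldehyde before any polyene is present and sets out from 13. The same aqueous acid, now acting on a small molecule without a polyene, should give the iodo hydroxy aldehyde F2. Olefination with the dianion of 27 under the conditions of step 18 should give the iodo enone with the complete lower chain F3. Copper-catalysed amidation with 21 under the conditions of step 12, with a full equivalent of CuI if the cyclopentenone enolate binds the metal, is then the last bond formation and returns to the route at 29.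

Step 18. Proton transfer from the N–H and O–H groups of 28 to the doubly charged, poorly soluble reagent may stall the addition, the excess base may degrade the epoxy ketone, and the E geometry of the new alkene may erode. The fallback forms the lower amide bond last and sets out from 28. Acid 23 is first converted (allyl bromide, K2CO3, DMF) into the allyl phosphonate F4. Its mono-anion (one equivalent of LiN(SiMe3)2, THF, −78 °C), which behaves like the reagent of step 10, should give the allyl trienoate F5. Neutral deallylation (Pd(PPh3)4 cat., morpholine, THF, rt) should free the trienoic acid F6, and carbodiimide coupling with 26 as in step 16 returns to the route at 29.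

Further compounds
F1 | step 3 | (4R,5S,6R)-4-(1,3-dioxolan-2-yl)-5,6-epoxy-4-hydroxycyclohex-2-en-1-one, mirror image of 12 | C1=C[C@](O)(C3OCCO3)[C@H]2O[C@H]2C1=O
F2 | step 17 | (4S,5R,6S)-5,6-epoxy-4-formyl-4-hydroxy-2-iodocyclohex-2-en-1-one | IC1=C[C@@](O)(C=O)[C@@H]2O[C@@H]2C1=O
F3 | step 17 | (2E,4E,6E)-7-[(4S,5R,6S)-5,6-epoxy-4-hydroxy-2-iodo-1-oxocyclohex-2-en-4-yl]-N-(2-hydroxy-5-oxocyclopent-1-en-1-yl)hepta-2,4,6-trienamide | IC1=C[C@@](O)(/C=C/C=C/C=C/C(=O)NC3=C(O)CCC3=O)[C@@H]2O[C@@H]2C1=O
F4 | step 18 | allyl (2E,4E)-6-(diethoxyphosphoryl)hexa-2,4-dienoate | C=CCOC(=O)/C=C/C=C/CP(=O)(OCC)OCC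
F5 | step 18 | allyl (2E,4E,6E)-hepta-2,4,6-trienoate carrying at C7 the (4S,5R,6S) core of 28 with its (8R)-trienamide | CC[C@@H](C)/C=C/C=C/C=C/C(=O)NC1=C[C@@](O)(/C=C/C=C/C=C/C(=O)OCC=C)[C@@H]2O[C@@H]2C1=O
F6 | step 18 | the corresponding free (2E,4E,6E)-hepta-2,4,6-trienoic acid | CC[C@@H](C)/C=C/C=C/C=C/C(=O)NC1=C[C@@](O)(/C=C/C=C/C=C/C(O)=O)[C@@H]2O[C@@H]2C1=O
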